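The ring is numbered O1, C2–C6 and the side chain C1′–C21′. The ring oxygen on C6 and the hydroxyls on C2′ and C4′ are all syn, and C4 and C6′ can both derive from carboxyl carbons, so C4–C6′ is a latent meso nonanedioate with its mirror plane through C2′. The route builds this meso triol diester two-directionally and lets a hydrolase cleave one of its two enantiotopic ester groups. That one operation fixes three stereocentres in the absolute sense and differentiates the termini. The acid end becomes a temporary δ-lactone that the C7′–C21′ acetylide opens, C4′ then relays its configuration to C6′, and the ester end becomes the dihydropyranone.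

Key step: step 4

Assumption: the hydrolase found by screening cleaves the ester group at C6′ of the meso dimethyl ester (the arm whose carbinol is S); a hit of the opposite sense would be used with the roles of the two termini exchanged.

Step 1
Reactants: 1 diethyl 3-hydroxypentanedioate (diethyl 3-hydroxyglutarate)
Product: 2 di-tert-butyl 5-hydroxy-3,7-dioxononanedioate
Conditions: t-BuOAc (7 equiv), LDA (7 equiv), THF, −78 °C; then 1, −78 → −30 °C; aq. NH4Cl
Reagents that add atoms: tert-butyl acetate, CC(=O)OC(C)(C)C
Why: Two-directional crossed Claisen condensation; the lithium enolate of tert-butyl acetate does not self-condense at low temperature and should acylate both ethyl ester groups of the alkoxide of 1, the β-keto ester products being held as enolates, and no stereocentre is formed.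

Step 2
Reactants: 2
Product: 4 di-tert-butyl (3R,5r,7S)-3,5,7-trihydroxynonanedioate (meso; all-syn), via syn-dihydroxy ketone 3 (not isolated)
Conditions: Et2BOMe (1.2 equiv), NaBH4, THF–MeOH 4:1, −78 °C; AcOH, MeOH co-evaporation; second identical cycle
Reagents that add atoms: none
Why: Narasaka–Prasad reduction run twice; in each cycle the C5 hydroxyl forms a six-membered diethylboron chelate with one β-ketone and external hydride adds axially to the half-chair, so each new carbinol should be 1,3-syn to C5 and the all-syn meso triol should result.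

Step 3
Reactants: 4
Product: 5 dimethyl (3R,5r,7S)-3,5,7-trihydroxynonanedioate (meso)
Conditions: HCl (from AcCl), MeOH, 40 °C; then cat. K2CO3, MeOH, 0 °C; neutralise, crystallise
Reagents that add atoms: methanol, CO
Why: Acid-catalysed transesterification (tert-butyl cleavage and Fischer esterification) gives the methyl esters an esterase accepts without touching the carbinol centres; the excess methanol and the brief basic methanolysis should keep the open dihydroxy ester in favour over the δ-lactone.

Step 4
Reactants: 5
Product: 6 (3S,5R,7R)-3,5,7-trihydroxy-9-methoxy-9-oxononanoic acid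
Conditions: pig liver esterase (or the best hit of a hydrolase panel), phosphate buffer pH 7.5, 25 °C, pH-stat (1.0 equiv NaOH); wash at pH 8, acidify to pH 3, EtOAc
Reagents that add atoms: water, O
Why: A serine hydrolase acylates its active-site serine with one of the two enantiotopic methyl esters of meso 5 and water cleaves the acyl-enzyme, so that only 6 and methanol should form; the closest known reaction type is the esterase or lipase desymmetrisation of meso and prochiral 3-oxygenated glutarate and pimelate diesters. No ring is closed and no new stereocentre is made: the choice between two mirror-image arms turns pseudoasymmetric C2′ into a true stereocentre and fixes the absolute configuration of C6, C2′ and C4′ together. The controlling element is the chiral acyl-binding site, which meets a β-hydroxy ester of R configuration in one arm and of S configuration in the other, the difference sitting two atoms from the reacting carbonyl. The step needs enantiotopic-group selectivity and a stop at the half-ester; the first rests on that proximity, the second on the poor binding of the anionic half-ester. Any further hydrolysis to the achiral diacid should consume the minor enantiomer of 6 faster and so raise the enantiomeric purity of what remains. Unreacted 5 and any neutral lactone are removed by the wash at pH 8 before 6 is extracted at pH 3.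

Step 5
Reactants: 6
Product: 7 methyl (3R)-3-hydroxy-4-[(2R,4S)-4-hydroxy-6-oxooxan-2-yl]butanoate
Conditions: EDC·HCl (1.2 equiv), CH2Cl2 (0.01 M), 0 °C → rt
Reagents that add atoms: none
Why: Carbodiimide-mediated lactonisation; only the free acid is activated and only the C2′ hydroxyl can reach it through a six-membered ring (C4′-OH would give a β-lactone, C6-OH an eight-membered ring), so the δ-lactone should form with no change at any stereocentre.

Step 6
Reactants: 8 (S)-epichlorohydrin; 9 decylmagnesium bromide
Product: 10 (S)-1-chlorotridecan-2-ol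
Conditions: CuI (10 mol%), THF, −40 → 0 °C; aq. NH4Cl
Reagents that add atoms: none
Why: Copper-catalysed Grignard opening of the epoxide at its unsubstituted carbon; the stereocentre is not touched and becomes C10′.

Step 7
Reactants: 10
Product: 12 (S)-pentadec-1-yn-4-ol, via (S)-2-undecyloxirane 11 (not isolated)
Conditions: lithium acetylide–ethylenediamine complex (3 equiv), DMSO, 0 °C → rt
Reagents that add atoms: lithium acetylide–ethylenediamine complex, [Li]C#C.NCCN
Why: The acetylide first acts as base and closes the chlorohydrin to epoxide 11 (intramolecular Williamson reaction), then opens it at the terminal carbon (SN2 epoxide alkynylation), so C10′ should keep its configuration.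

Step 8
Reactants: 12
Product: 13 (S)-tert-butyldimethyl(pentadec-1-yn-4-yloxy)silane
Conditions: TBSCl, imidazole, DMF, rt
Reagents that add atoms: tert-butyldimethylsilyl chloride, CC(C)(C)[Si](C)(C)Cl
Why: Standard silylation of a secondary alcohol; the ether survives all steps up to the final acid treatment.

Step 9
Reactants: 7; 13
Product: 15 methyl (3R,5R,7S,13S)-13-[(tert-butyldimethylsilyl)oxy]-3,5,7-trihydroxy-9-oxotetracos-10-ynoate (open-chain form; in equilibrium with its lactol), via alkynyllithium 14 (not isolated)
Conditions: 13 (3.3 equiv), n-BuLi (3.2 equiv), THF, −78 °C; then 7, −78 → −50 °C; aq. NH4Cl at −78 °C; excess 13 recovered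
Reagents that add atoms: none
Why: Acylation of a lithium acetylide by a δ-lactone; after the excess acetylide has deprotonated both hydroxyls, the lactone carbonyl should be more electrophilic than the methyl ester next to an alkoxide, and the tetrahedral lithium lactolate should hold until work-up and so prevent a second addition.

Step 10
Reactants: 15
Product: 16 methyl (3R,5R,7S,13S)-13-[(tert-butyldimethylsilyl)oxy]-3,5,7-trihydroxy-9-oxotetracosanoate
Conditions: H2 (1 atm), 10% Pd/C, EtOAc, rt
Reagents that add atoms: none
Why: Heterogeneous hydrogenation should saturate the alkyne while ketone, ester and silyl ether stay inert; it also removes the risk of 6-endo cyclisation of the β-hydroxy ynone.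

Step 11
Reactants: 16
Product: 17 methyl (3R,5R,7R,9R,13S)-13-[(tert-butyldimethylsilyl)oxy]-3,5,7,9-tetrahydroxytetracosanoate
Conditions: Et2BOMe (3 equiv), NaBH4, THF–MeOH 4:1, −78 °C; AcOH, MeOH co-evaporation
Reagents that add atoms: none
Why: Narasaka–Prasad reduction; the C4′ hydroxyl, β to the C6′ ketone, forms the boron chelate and axial hydride delivery should set C6′ syn to C4′, completing the all-syn C6/C2′/C4′/C6′ array, while the methyl ester is not reduced at −78 °C.

Step 12
Reactants: 17
Product: 18 methyl ester bis-acetonide (C4 CO2Me; cis-1,3-dioxanes across O6/O2′ and O4′/O6′; C10′ OTBS)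
Conditions: 2,2-dimethoxypropane, PPTS (cat.), acetone, rt
Reagents that add atoms: 2,2-dimethoxypropane, COC(C)(C)OC
Why: Acetalisation under thermodynamic control; the four syn-1,3-related hydroxyls can pair completely only as C6/C2′ and C4′/C6′, each pair giving a chair dioxane with equatorial substituents.

Step 13
Reactants: 18
Product: 19 aldehyde bis-acetonide (C4 CHO; otherwise as 18)
Conditions: DIBAL-H (1.1 equiv), CH2Cl2, −78 °C; Rochelle salt
Reagents that add atoms: none
Why: Partial reduction of a methyl ester by DIBAL-H; the aluminium hemiacetal, stabilised by the β-acetal oxygen, should collapse to the aldehyde only on work-up.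

Step 14
Reactants: 19
Product: 20 (Z)-enoate bis-acetonide (methyl ester at C2; C3=C4 Z; otherwise as 18)
Conditions: (CF3CH2O)2P(O)CH2CO2Me, KHMDS, 18-crown-6, THF, −78 °C
Reagents that add atoms: methyl bis(2,2,2-trifluoroethyl)phosphonoacetate, COC(=O)CP(=O)(OCC(F)(F)F)OCC(F)(F)F
Why: Still–Gennari olefination; the electron-poor phosphonate with a dissociated potassium counter-ion eliminates quickly from the kinetic syn adduct and should give the (Z)-enoate.

Step 15
Reactants: 20
Product: 22 (6S)-6-[(2R,4R,6R,10S)-2,4,6,10-tetrahydroxyhenicosyl]-5,6-dihydro-2H-pyran-2-one (target), via seco-ester pentaol 21 (not isolated)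
Conditions: 3 M aq. HCl, THF, rt
Reagents that add atoms: none
Why: Acid hydrolysis of both acetonides and the silyl ether followed by acid-catalysed lactonisation; in 21 only the C6 hydroxyl can close a six-membered ring onto the (Z)-ester, and the absence of base should avoid oxa-Michael addition of the C2′ hydroxyl.

Compound list
1 | diethyl 3-hydroxypentanedioate | CCOC(=O)CC(O)CC(=O)OCC | starting material
2 | di-tert-butyl 5-hydroxy-3,7-dioxononanedioate | CC(C)(C)OC(=O)CC(=O)CC(O)CC(=O)CC(=O)OC(C)(C)C | intermediate
3 | di-tert-butyl syn-3,5-dihydroxy-7-oxononanedioate (racemic; one enantiomer drawn) | CC(C)(C)OC(=O)C[C@@H](O)C[C@@H](O)CC(=O)CC(=O)OC(C)(C)C | intermediate (not isolated)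
4 | di-tert-butyl (3R,5r,7S)-3,5,7-trihydroxynonanedioate (meso) | CC(C)(C)OC(=O)C[C@@H](O)C[C@@H](O)C[C@@H](O)CC(=O)OC(C)(C)C | intermediate
5 | dimethyl (3R,5r,7S)-3,5,7-trihydroxynonanedioate (meso) | COC(=O)C[C@@H](O)C[C@@H](O)C[C@@H](O)CC(=O)OC | intermediate
6 | (3S,5R,7R)-3,5,7-trihydroxy-9-methoxy-9-oxononanoic acid | OC(=O)C[C@@H](O)C[C@@H](O)C[C@@H](O)CC(=O)OC | intermediate
7 | methyl (3R)-3-hydroxy-4-[(2R,4S)-4-hydroxy-6-oxooxan-2-yl]butanoate | O=C1C[C@@H](O)C[C@@H](O1)C[C@@H](O)CC(=O)OC | intermediate
8 | (S)-epichlorohydrin | ClC[C@@H]1CO1 | starting material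
9 | decylmagnesium bromide | CCCCCCCCCC[Mg]Br | starting material
10 | (S)-1-chlorotridecan-2-ol | ClC[C@@H](O)CCCCCCCCCCC | intermediate
11 | (S)-2-undecyloxirane | CCCCCCCCCCC[C@H]1CO1 | intermediate (not isolated)
12 | (S)-pentadec-1-yn-4-ol | C#CC[C@@H](O)CCCCCCCCCCC | intermediate
13 | (S)-tert-butyldimethyl(pentadec-1-yn-4-yloxy)silane | C#CC[C@@H](O[Si](C)(C)C(C)(C)C)CCCCCCCCCCC | intermediate
14 | lithium acetylide of 13 | [Li]C#CC[C@@H](O[Si](C)(C)C(C)(C)C)CCCCCCCCCCC | intermediate (not isolated)
15 | methyl (3R,5R,7S,13S)-13-[(tert-butyldimethylsilyl)oxy]-3,5,7-trihydroxy-9-oxotetracos-10-ynoate | COC(=O)C[C@H](O)C[C@H](O)C[C@H](O)CC(=O)C#CC[C@@H](O[Si](C)(C)C(C)(C)C)CCCCCCCCCCC | intermediate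
16 | methyl (3R,5R,7S,13S)-13-[(tert-butyldimethylsilyl)oxy]-3,5,7-trihydroxy-9-oxotetracosanoate | COC(=O)C[C@H](O)C[C@H](O)C[C@H](O)CC(=O)CCC[C@@H](O[Si](C)(C)C(C)(C)C)CCCCCCCCCCC | intermediate
17 | methyl (3R,5R,7R,9R,13S)-13-[(tert-butyldimethylsilyl)oxy]-3,5,7,9-tetrahydroxytetracosanoate | COC(=O)C[C@H](O)C[C@H](O)C[C@H](O)C[C@H](O)CCC[C@@H](O[Si](C)(C)C(C)(C)C)CCCCCCCCCCC | intermediate
18 | methyl ester bis-acetonide (O6/O2′ and O4′/O6′ acetonides; C10′ OTBS) | COC(=O)C[C@H]1C[C@H](OC(C)(C)O1)C[C@H]2C[C@H](OC(C)(C)O2)CCC[C@@H](O[Si](C)(C)C(C)(C)C)CCCCCCCCCCC | intermediate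
19 | aldehyde bis-acetonide (C4 CHO) | O=CC[C@H]1C[C@H](OC(C)(C)O1)C[C@H]2C[C@H](OC(C)(C)O2)CCC[C@@H](O[Si](C)(C)C(C)(C)C)CCCCCCCCCCC | intermediate
20 | (Z)-enoate bis-acetonide | COC(=O)/C=C\C[C@H]1C[C@H](OC(C)(C)O1)C[C@H]2C[C@H](OC(C)(C)O2)CCC[C@@H](O[Si](C)(C)C(C)(C)C)CCCCCCCCCCC | intermediate
21 | seco-ester pentaol (methyl (Z)-5,7,9,11,15-pentahydroxyhexacos-2-enoate, configuration as in 22) | COC(=O)/C=C\C[C@H](O)C[C@H](O)C[C@H](O)C[C@H](O)CCC[C@@H](O)CCCCCCCCCCC | intermediate (not isolated)
22 | (6S)-6-[(2R,4R,6R,10S)-2,4,6,10-tetrahydroxyhenicosyl]-5,6-dihydro-2H-pyran-2-one | CCCCCCCCCCC[C@H](O)CCC[C@@H](O)C[C@@H](O)C[C@@H](O)C[C@@H]1CC=CC(=O)O1 | target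

Total step count: 15. Longest linear sequence: 12 (steps 1–5 and 9–15); steps 6–8 make the alkyne fragment.

Steps most likely to fail

Step 4. The hydrolase may discriminate poorly between the two enantiotopic ester arms, or hydrolyse on to the diacid, so that the half-ester is formed in low enantiomeric purity or yield. The fallback replaces desymmetrisation by a classical resolution that recycles through the meso compound. It sets out from 5: one equivalent of LiOH in THF–water at 0 °C gives the racemic half-ester, that is 6 together with the antipodal half-ester F1. Crystallisation with one enantiomer of 1-phenylethylamine from ethyl acetate–ethanol gives the 1-phenylethylammonium salt F2 of 6 (the handedness of the amine is selected so that it gives the less soluble salt with 6). Dilute HCl releases 6, where the route is rejoined. F1 from the mother liquor is re-esterified with TMSCHN2 to meso 5 and used again.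

Step 9. The excess acetylide may attack the methyl ester or enolise the lactone, and the lithium alkoxides may undergo retro-aldol cleavage, so that mono-addition at the lactone carbonyl is not clean. The fallback replaces the polyanion chemistry by a masked substrate and a stoichiometric nucleophile. It sets out from 7: TESCl and imidazole give the bis(triethylsilyl) ether F3; 1.1 equivalents of 14 at −78 °C open its lactone to the ynone F4; hydrogenation over Pd/C gives the saturated ketone F5; AcOH–THF–water removes both triethylsilyl groups while the C10′ TBS ether stays, and gives 16, where the route is rejoined.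

Step 14. The β-acetal oxygen of the aldehyde may be eliminated under the basic olefination, or the kinetic Z selectivity may be eroded to give E ester that cannot lactonise. The fallback makes the Z alkene by semi-hydrogenation of an alkyne instead of by a Z-selective olefination. It sets out from 19: CBr4 and PPh3 give the dibromoalkene F6 without base; n-BuLi (2 equiv) and then methyl chloroformate give the ynoate F7 (Corey–Fuchs sequence); hydrogenation over Lindlar catalyst with quinoline gives 20, where the route is rejoined.

Further compounds
F1 | step 4 | (3R,5S,7S)-3,5,7-trihydroxy-9-methoxy-9-oxononanoic acid (enantiomer of 6) | OC(=O)C[C@H](O)C[C@H](O)C[C@H](O)CC(=O)OC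
F2 | step 4 | 1-phenylethylammonium salt of 6 (the SMILES omits the configuration of the amine) | [O-]C(=O)C[C@@H](O)C[C@@H](O)C[C@@H](O)CC(=O)OC.CC([NH3+])c1ccccc1
F3 | step 9 | bis(triethylsilyl) ether of 7 | O=C1C[C@@H](O[Si](CC)(CC)CC)C[C@@H](O1)C[C@@H](O[Si](CC)(CC)CC)CC(=O)OC
F4 | step 9 | ynone with TES ethers at O6 and O4′ and free C2′ hydroxyl | COC(=O)C[C@H](O[Si](CC)(CC)CC)C[C@H](O)C[C@H](O[Si](CC)(CC)CC)CC(=O)C#CC[C@@H](O[Si](C)(C)C(C)(C)C)CCCCCCCCCCC
F5 | step 9 | saturated ketone with TES ethers at O6 and O4′ | COC(=O)C[C@H](O[Si](CC)(CC)CC)C[C@H](O)C[C@H](O[Si](CC)(CC)CC)CC(=O)CCC[C@@H](O[Si](C)(C)C(C)(C)C)CCCCCCCCCCC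
F6 | step 14 | 1,1-dibromoalkene bis-acetonide | BrC(Br)=CC[C@H]1C[C@H](OC(C)(C)O1)C[C@H]2C[C@H](OC(C)(C)O2)CCC[C@@H](O[Si](C)(C)C(C)(C)C)CCCCCCCCCCC
F7 | step 14 | ynoate bis-acetonide | COC(=O)C#CC[C@H]1C[C@H](OC(C)(C)O1)C[C@H]2C[C@H](OC(C)(C)O2)CCC[C@@H](O[Si](C)(C)C(C)(C)C)CCCCCCCCCCC
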